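**Plan**
- **Cuts:** (i) the six O–benzyl bonds. (ii) The two ketone carbons on C3 and C4 are rejoined as the C=C of a 1,2-diarylcyclobutene fused to the oxolane at C3–C4. (iii) C3–C and C4–C are cut together ([2+2]) to dihydrofuran 10 and alkyne 16. (iv) 10 is cut at C3=C4 (metathesis) and at one O–C bond (allylic etherification), and 16 at both C(sp)–aryl bonds.
- **Enabling feature:** oxolane C3 and C4 carry identical 2,4-dihydroxybenzoyl groups on one face, and C2 and C5 carry 4-hydroxyphenyl groups on the other. The ring is therefore meso and maps onto a syn addition of a symmetric two-carbon unit to the open face of a C3=C4 alkene.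
- **Forward order:** oxolane ring (step 6), cyclobutene ring (step 10), cyclobutene opened to the cis-diketone (step 11), benzyl groups removed (step 12).
- **Stereochemistry:** C2/C5 come from two iridium-catalysed allylic substitutions run with mirror-image ligands (R + S = meso, hence cis after ring closure). C3/C4 come from suprafacial addition anti to both aryl groups.

Key step: step 10

Remark (assumption): the target has a mirror plane through O1 and the midpoint of C3–C4. The SMILES therefore describes an achiral meso compound, (2R,3R,4S,5S), and "single enantiomer" is taken to mean this one diastereomer.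

Notation: L is one enantiomer of the BINOL-derived N,N-bis(1-phenylethyl)phosphoramidite, namely the one that delivers (R)-7. ent-L is its mirror image. Because the ether 9 is meso, only the opposite sense of the two iridium steps matters.

Step 1
Reactants: 1 4-(benzyloxy)benzaldehyde; 2 triethyl phosphonoacetate
Product: 3 ethyl (E)-3-[4-(benzyloxy)phenyl]prop-2-enoate
Conditions: LiCl, DBU, MeCN, rt
Reagents that add atoms: none
Why: The Horner–Wadsworth–Emmons olefination of an aromatic aldehyde with a stabilised phosphonate is reliably E-selective, and the mild amine base leaves the benzyl ether untouched.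

Step 2
Reactants: 3 ethyl (E)-3-[4-(benzyloxy)phenyl]prop-2-enoate
Product: 4 (E)-3-[4-(benzyloxy)phenyl]prop-2-en-1-ol
Conditions: DIBAL-H (2.3 equiv), CH2Cl2, −78 → 0 °C; aq. Rochelle salt
Reagents that add atoms: none
Why: DIBAL-H reduction of an α,β-unsaturated ester proceeds by clean 1,2-hydride delivery to the allylic alcohol with the E-alkene preserved.

Step 3
Reactants: 4 (E)-3-[4-(benzyloxy)phenyl]prop-2-en-1-ol
Product: 5 tert-butyl (E)-3-[4-(benzyloxy)phenyl]prop-2-en-1-yl carbonate
Conditions: Boc2O, DMAP (cat.), THF, 0 °C → rt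
Reagents that add atoms: di-tert-butyl dicarbonate, CC(C)(C)OC(=O)OC(=O)OC(C)(C)C
Why: DMAP-catalysed O-acylation gives the linear carbonate, and the tert-butyl carbonate is chosen because it releases only poorly nucleophilic tert-butoxide, which should not compete in steps 4 and 5.

Step 4
Reactants: 5 tert-butyl (E)-3-[4-(benzyloxy)phenyl]prop-2-en-1-yl carbonate
Product: 7 (R)-1-[4-(benzyloxy)phenyl]prop-2-en-1-ol, via triethylsilyl ether 6 (not isolated)
Conditions: [Ir(cod)Cl]2 (2 mol %), L (4 mol %), Et3SiOK (2 equiv), CH2Cl2, rt; then TBAF, THF, 0 °C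
Reagents that add atoms: potassium triethylsilanolate, CC[Si](CC)(CC)[O-].[K+]
Why: In this iridium-catalysed asymmetric allylic substitution the silanolate acts as a hydroxide surrogate and attacks the aryl-bearing terminus of the π-allyl complex, the chiral ligand sets the (R) centre, and fluoride removes the silyl group without acid that could ionise the benzylic, allylic alcohol.

Step 5
Reactants: 7 (R)-1-[4-(benzyloxy)phenyl]prop-2-en-1-ol; 5 tert-butyl (E)-3-[4-(benzyloxy)phenyl]prop-2-en-1-yl carbonate
Product: 9 meso-(R,S)-bis{1-[4-(benzyloxy)phenyl]prop-2-en-1-yl} ether, via copper(I) alkoxide 8 (not isolated)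
Conditions: 7, n-BuLi, THF, 0 °C; CuI, rt; then 5, [Ir(cod)Cl]2 (2 mol %), ent-L (4 mol %), THF, rt
Reagents that add atoms: none
Why: Iridium-catalysed branched-selective allylic etherification with copper(I) alkoxides of secondary alcohols is catalyst-controlled, so ent-L should set the new centre as (S) while the C–O bond of 7 is untouched and stays (R), which gives the meso ether.

Step 6
Reactants: 9 meso-(R,S)-bis{1-[4-(benzyloxy)phenyl]prop-2-en-1-yl} ether
Product: 10 meso cis-(2R,5S)-2,5-bis[4-(benzyloxy)phenyl]-2,5-dihydrofuran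
Conditions: (H2IMes)(PCy3)Cl2Ru=CHPh (3 mol %), CH2Cl2 (0.02 M), 40 °C
Reagents that add atoms: none
Why: Ring-closing metathesis of a bis(allyl) ether closes the five-membered ring with loss of ethene and touches neither C–O stereocentre, so the meso ether can only give the cis isomer.

Step 7
Reactants: 11 4-bromoresorcinol
Product: 12 2,4-bis(benzyloxy)-1-bromobenzene
Conditions: BnBr (2.2 equiv), K2CO3, DMF, 60 °C
Reagents that add atoms: benzyl bromide, BrCc1ccccc1
Why: The Williamson ether synthesis on both phenols installs a group that survives palladium, cobalt and cold ozone and can be removed at the end without acid or base.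

Step 8
Reactants: 12 2,4-bis(benzyloxy)-1-bromobenzene; 13 trimethylsilylacetylene
Product: 14 {[2,4-bis(benzyloxy)phenyl]ethynyl}trimethylsilane
Conditions: PdCl2(PhCN)2 (3 mol %), P(t-Bu)3·HBF4 (6 mol %), CuI (2 mol %), i-Pr2NH, dioxane, rt → 50 °C
Reagents that add atoms: none
Why: In this Sonogashira coupling the bulky, electron-rich phosphine enables oxidative addition into the electron-rich, ortho-alkoxylated aryl bromide below the boiling point of the alkyne.

Step 9
Reactants: 14 {[2,4-bis(benzyloxy)phenyl]ethynyl}trimethylsilane; 12 2,4-bis(benzyloxy)-1-bromobenzene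
Product: 16 bis[2,4-bis(benzyloxy)phenyl]acetylene, via terminal alkyne 15 (not isolated)
Conditions: PdCl2(PPh3)2 (5 mol %), CuI (5 mol %), CsF (2 equiv), Et3N/H2O/PEG-200, 80 °C
Reagents that add atoms: none
Why: Fluoride-triggered protodesilylation releases the terminal alkyne slowly and a second Sonogashira coupling consumes it at once, which keeps its concentration low and suppresses Glaser homocoupling.

Step 10
Reactants: 10 meso cis-(2R,5S)-2,5-bis[4-(benzyloxy)phenyl]-2,5-dihydrofuran; 16 bis[2,4-bis(benzyloxy)phenyl]acetylene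
Product: 17 (1R,2S,4R,5S)-6,7-bis[2,4-bis(benzyloxy)phenyl]-2,4-bis[4-(benzyloxy)phenyl]-3-oxabicyclo[3.2.0]hept-6-ene (meso; cis ring fusion; both C2/C4 aryl groups on the face opposite the cyclobutene)
Conditions: CoBr2(dppp) (10 mol %), Zn (30 mol %), NaBArF (15 mol %), CH2Cl2, rt → 40 °C; 10 in slight excess, the surplus to be recovered
Reagents that add atoms: none
Why: Zinc and NaBArF should turn the precatalyst into a cationic (dppp)Co(I) species that binds 16 and the C3=C4 alkene of 10, couples them oxidatively to a cobaltacyclopentene and releases the product by C(sp2)–C(sp3) reductive elimination. The closest known reaction type is the cobalt–diphosphine-catalysed [2+2] cycloaddition of internal aryl alkynes with cyclopentene and related unstrained cis ring alkenes, of which 10 is the 3-oxa analogue. The one ring that closes, the cyclobutene, does so in this formal [2+2] mode, with both new bonds (C1–C7 and C5–C6, the later C3–C(=O) and C4–C(=O) bonds) arising in a single catalytic cycle. C1 and C5 are the new stereocentres: their mutual cis relation follows from suprafacial delivery of both bonds through the metallacycle, and their trans relation to C2 and C4 follows from the two cis aryl groups, which block one face of the nearly flat dihydrofuran and force cobalt and alkyne onto the other. The step needs this facial selectivity and also chemoselectivity for reductive elimination over β-hydride elimination (Alder-ene outcome), alkene migration and alkyne cyclotrimerisation; the levers are the larger bite angle of dppp, the ortho-benzyloxy bulk of 16, and NaBArF in place of a zinc halide Lewis acid that could ionise the allylic, benzylic C–O bonds. Both partners are symmetric, so no regiochemical issue exists and the product stays meso.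

Step 11
Reactants: 17 (1R,2S,4R,5S)-6,7-bis[2,4-bis(benzyloxy)phenyl]-2,4-bis[4-(benzyloxy)phenyl]-3-oxabicyclo[3.2.0]hept-6-ene
Product: 19 [(2R,3R,4S,5S)-2,5-bis[4-(benzyloxy)phenyl]oxolane-3,4-diyl]bis{[2,4-bis(benzyloxy)phenyl]methanone}, via ozonide 18 (not isolated)
Conditions: O3/O2, CH2Cl2, −78 °C, Sudan Red 7B as end-point indicator; N2 purge; PPh3, −78 °C → rt
Reagents that add atoms: ozone, [O-][O+]=O
Why: In this Criegee ozonolysis the strained, electron-rich tetrasubstituted stilbene-type alkene should take up ozone far faster than the alkoxyarenes or benzylic C–H bonds, the ketone and carbonyl oxide recombine intramolecularly to the ozonide, and neutral phosphine reduction unveils both ketones without disturbing C3 and C4.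

Step 12
Reactants: 19 [(2R,3R,4S,5S)-2,5-bis[4-(benzyloxy)phenyl]oxolane-3,4-diyl]bis{[2,4-bis(benzyloxy)phenyl]methanone}
Product: 20 [(2R,3R,4S,5S)-2,5-bis(4-hydroxyphenyl)oxolane-3,4-diyl]bis[(2,4-dihydroxyphenyl)methanone] (target, meso)
Conditions: H2 (1 atm), 10 % Pd/C, THF/MeOH, rt, stopped after uptake of six equivalents
Reagents that add atoms: none
Why: Catalytic hydrogenolysis cleaves aryl benzyl ethers much faster than the hindered ring C–O bonds or the hydrogen-bonded aryl ketones, and the neutral medium avoids enolisation at C3/C4, retro-oxa-Michael opening and Paal–Knorr-type dehydration of the cis-1,4-diketone.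

**Compound list**

1 | 4-(benzyloxy)benzaldehyde | O=Cc1ccc(OCc2ccccc2)cc1 | starting material
2 | triethyl phosphonoacetate | CCOC(=O)CP(=O)(OCC)OCC | starting material
3 | ethyl (E)-3-[4-(benzyloxy)phenyl]prop-2-enoate | CCOC(=O)/C=C/c1ccc(OCc2ccccc2)cc1 | intermediate
4 | (E)-3-[4-(benzyloxy)phenyl]prop-2-en-1-ol | OC/C=C/c1ccc(OCc2ccccc2)cc1 | intermediate
5 | tert-butyl (E)-3-[4-(benzyloxy)phenyl]prop-2-en-1-yl carbonate | CC(C)(C)OC(=O)OC/C=C/c1ccc(OCc2ccccc2)cc1 | intermediate
6 | (R)-{1-[4-(benzyloxy)phenyl]prop-2-en-1-yloxy}triethylsilane (not isolated) | C=C[C@@H](O[Si](CC)(CC)CC)c1ccc(OCc2ccccc2)cc1 | intermediate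
7 | (R)-1-[4-(benzyloxy)phenyl]prop-2-en-1-ol | C=C[C@@H](O)c1ccc(OCc2ccccc2)cc1 | intermediate
8 | copper(I) (R)-1-[4-(benzyloxy)phenyl]prop-2-en-1-olate (not isolated) | C=C[C@@H]([O-])c1ccc(OCc2ccccc2)cc1.[Cu+] | intermediate
9 | meso-(R,S)-bis{1-[4-(benzyloxy)phenyl]prop-2-en-1-yl} ether | C=C[C@@H](O[C@@H](C=C)c1ccc(OCc2ccccc2)cc1)c1ccc(OCc2ccccc2)cc1 | intermediate
10 | meso cis-(2R,5S)-2,5-bis[4-(benzyloxy)phenyl]-2,5-dihydrofuran | O(Cc1ccccc1)c1ccc(cc1)[C@H]1C=C[C@H](O1)c1ccc(OCc2ccccc2)cc1 | intermediate
11 | 4-bromoresorcinol | Oc1ccc(Br)c(O)c1 | starting material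
12 | 2,4-bis(benzyloxy)-1-bromobenzene | Brc1ccc(OCc2ccccc2)cc1OCc1ccccc1 | intermediate
13 | trimethylsilylacetylene | C#C[Si](C)(C)C | starting material
14 | {[2,4-bis(benzyloxy)phenyl]ethynyl}trimethylsilane | C[Si](C)(C)C#Cc1ccc(OCc2ccccc2)cc1OCc1ccccc1 | intermediate
15 | 2,4-bis(benzyloxy)-1-ethynylbenzene (not isolated) | C#Cc1ccc(OCc2ccccc2)cc1OCc1ccccc1 | intermediate
16 | bis[2,4-bis(benzyloxy)phenyl]acetylene | C(#Cc1ccc(OCc2ccccc2)cc1OCc1ccccc1)c1ccc(OCc2ccccc2)cc1OCc1ccccc1 | intermediate
17 | (1R,2S,4R,5S)-6,7-bis[2,4-bis(benzyloxy)phenyl]-2,4-bis[4-(benzyloxy)phenyl]-3-oxabicyclo[3.2.0]hept-6-ene, meso | C1(c2ccc(OCc3ccccc3)cc2OCc2ccccc2)=C(c2ccc(OCc3ccccc3)cc2OCc2ccccc2)[C@@H]2[C@H]1[C@@H](c1ccc(OCc3ccccc3)cc1)O[C@H]2c1ccc(OCc2ccccc2)cc1 | intermediate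
18 | ozonide of 17: 2,3,7-trioxabicyclo[2.2.1]heptane with the two 2,4-bis(benzyloxy)phenyl groups at the bridgeheads, fused at C5–C6 to the 2,5-diaryloxolane; drawn with the oxolane syn to the one-oxygen bridge, the other orientation would serve equally (not isolated) | O(Cc1ccccc1)c1cc(OCc2ccccc2)ccc1[C@@]12OO[C@@](c3ccc(OCc4ccccc4)cc3OCc3ccccc3)(O1)[C@@H]3[C@H]2[C@@H](c1ccc(OCc2ccccc2)cc1)O[C@H]3c1ccc(OCc2ccccc2)cc1 | intermediate
19 | [(2R,3R,4S,5S)-2,5-bis[4-(benzyloxy)phenyl]oxolane-3,4-diyl]bis{[2,4-bis(benzyloxy)phenyl]methanone}, meso | O=C(c1ccc(OCc2ccccc2)cc1OCc1ccccc1)[C@@H]1[C@H](C(=O)c2ccc(OCc3ccccc3)cc2OCc2ccccc2)[C@@H](c2ccc(OCc3ccccc3)cc2)O[C@H]1c1ccc(OCc2ccccc2)cc1 | intermediate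
20 | [(2R,3R,4S,5S)-2,5-bis(4-hydroxyphenyl)oxolane-3,4-diyl]bis[(2,4-dihydroxyphenyl)methanone], CNP0237262.1 | O=C(c1ccc(O)cc1O)[C@@H]1[C@H](C(=O)c2ccc(O)cc2O)[C@@H](c2ccc(O)cc2)O[C@H]1c1ccc(O)cc1 | target

**Step count**
- Total step count: 12.
- Longest linear sequence: 9 steps (1–6, then 10–12). The alkyne branch (steps 7–9) runs in parallel.

**Steps most likely to fail**

1. **Step 10.**
 - *What may go wrong:* the hydrogens at the two aryl-bearing carbons lie on the same face as cobalt, so β-hydride elimination from the metallacycle may outrun ring closure. Chelation by the ortho-benzyloxy groups or steric crowding may stop turnover. Adventitious Lewis acid may open or isomerise the dihydrofuran.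
 - *Fallback (sets out from 10 and 12, returns at 17):* the alkyne is replaced by a far more electrophilic cumulene, and the second aryl group and the alkene are installed afterwards.
 - Bromide 12 is coupled under palladium catalysis with the Reformatsky-type zinc enolate of N,N-dimethylacetamide (α-arylation) to give 2-[2,4-bis(benzyloxy)phenyl]-N,N-dimethylacetamide F1.
 - Activation of F1 with Tf2O and 2,4,6-collidine in 1,2-dichloroethane in the presence of 10 generates a keteniminium ion. This undergoes the thermal [2+2] cycloaddition known for cyclopentene-type alkenes, again anti to the two aryl groups.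
 - Aqueous hydrolysis then gives the cis-fused 7-[2,4-bis(benzyloxy)phenyl]-2,4-bis[4-(benzyloxy)phenyl]-3-oxabicyclo[3.2.0]heptan-6-one F2.
 - Halogen–lithium exchange of 12 with n-BuLi gives [2,4-bis(benzyloxy)phenyl]lithium F3. After transmetallation with CeCl3 to curb enolisation, F3 adds to the ketone from the convex face to give 6,7-bis[2,4-bis(benzyloxy)phenyl]-2,4-bis[4-(benzyloxy)phenyl]-3-oxabicyclo[3.2.0]heptan-6-ol F4.
 - Syn dehydration with methyl N-(triethylammoniosulfonyl)carbamate toward the aryl-bearing carbon erases both transient centres and restores the symmetry in 17.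

2. **Step 11.**
 - *What may go wrong:* over-oxidation by ozone (attack on the resorcinol-type rings or oxidation of benzylic CH2 groups to benzoates), sluggish reduction of the fully substituted ozonide, or epimerisation next to the new ketones during work-up and chromatography.
 - *Fallback (sets out from 17, returns at 19):* the cleavage is split into two milder oxidations.
 - Stoichiometric OsO4 with pyridine in THF, followed by NaHSO3, dihydroxylates the cyclobutene from its convex face to give 6,7-bis[2,4-bis(benzyloxy)phenyl]-2,4-bis[4-(benzyloxy)phenyl]-3-oxabicyclo[3.2.0]heptane-6,7-diol F5.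
 - Glycol cleavage with Pb(OAc)4 in CH2Cl2 at 0 °C, helped by release of ring strain, then gives 19.

3. **Step 5.**
 - *What may go wrong:* loss of catalyst control with the hindered secondary alkoxide (a mismatched pairing that lets the trans-series ether form), attack at the unsubstituted allyl terminus, or slow turnover.
 - *Fallback (sets out from 5 and 7, returns at 9):* the stereochemistry is drawn from the substrates instead of the catalyst.
 - Carbonate 5 is taken through the procedure of step 4 with ent-L to give (S)-{1-[4-(benzyloxy)phenyl]prop-2-en-1-yloxy}triethylsilane F6 and, after fluoride, (S)-1-[4-(benzyloxy)phenyl]prop-2-en-1-ol F7.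
 - Methyl chloroformate and pyridine convert F7 into (S)-1-[4-(benzyloxy)phenyl]prop-2-en-1-yl methyl carbonate F8.
 - RhCl(PPh3)3 modified with P(OMe)3 then couples F8 with copper alkoxide 8 (made from 7 as in step 5) in THF at 0 °C → rt.
 - This rhodium-catalysed allylic etherification is regio-retentive and enantiospecific with net retention, so (S)-electrophile plus (R)-alkoxide should give meso 9.

**Further compounds**

F1 | step 10 | 2-[2,4-bis(benzyloxy)phenyl]-N,N-dimethylacetamide | CN(C)C(=O)Cc1ccc(OCc2ccccc2)cc1OCc1ccccc1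
F2 | step 10 | cis-fused 7-[2,4-bis(benzyloxy)phenyl]-2,4-bis[4-(benzyloxy)phenyl]-3-oxabicyclo[3.2.0]heptan-6-one (racemic, one enantiomer drawn; C7 aryl on the convex face) | O=C1[C@H](c2ccc(OCc3ccccc3)cc2OCc2ccccc2)[C@@H]2[C@H]1[C@@H](c1ccc(OCc3ccccc3)cc1)O[C@H]2c1ccc(OCc2ccccc2)cc1
F3 | step 10 | [2,4-bis(benzyloxy)phenyl]lithium | [Li]c1ccc(OCc2ccccc2)cc1OCc1ccccc1
F4 | step 10 | 6,7-bis[2,4-bis(benzyloxy)phenyl]-2,4-bis[4-(benzyloxy)phenyl]-3-oxabicyclo[3.2.0]heptan-6-ol (racemic, one enantiomer drawn; both aryl groups on the convex face, OH syn to C7–H) | O[C@@]1(c2ccc(OCc3ccccc3)cc2OCc2ccccc2)[C@H](c2ccc(OCc3ccccc3)cc2OCc2ccccc2)[C@@H]2[C@H]1[C@@H](c1ccc(OCc3ccccc3)cc1)O[C@H]2c1ccc(OCc2ccccc2)cc1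
F5 | step 11 | 6,7-bis[2,4-bis(benzyloxy)phenyl]-2,4-bis[4-(benzyloxy)phenyl]-3-oxabicyclo[3.2.0]heptane-6,7-diol (meso; both OH on the convex face) | O[C@]1(c2ccc(OCc3ccccc3)cc2OCc2ccccc2)[C@@](O)(c2ccc(OCc3ccccc3)cc2OCc2ccccc2)[C@@H]2[C@H]1[C@@H](c1ccc(OCc3ccccc3)cc1)O[C@H]2c1ccc(OCc2ccccc2)cc1
F6 | step 5 | (S)-{1-[4-(benzyloxy)phenyl]prop-2-en-1-yloxy}triethylsilane | C=C[C@H](O[Si](CC)(CC)CC)c1ccc(OCc2ccccc2)cc1
F7 | step 5 | (S)-1-[4-(benzyloxy)phenyl]prop-2-en-1-ol | C=C[C@H](O)c1ccc(OCc2ccccc2)cc1
F8 | step 5 | (S)-1-[4-(benzyloxy)phenyl]prop-2-en-1-yl methyl carbonate | C=C[C@H](OC(=O)OC)c1ccc(OCc2ccccc2)cc1
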